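| flask | substrate | reagent | remark | time |
|---|---|---|---|---|
| autumn | 0.10 M | 0.40 M | run made earlier |  |
| spring | 0.14 M | 0.40 M | run made earlier |  |
| noon | 0.22 M | 0.40 M | run made earlier |  |
| delta | 0.10 M | 0.400 M (fed, over 5.0 min) | all else is in the flask from the start; the feed brings no volume worth counting | 6.0 min |
| beta | 0.10 M (fed, over 5.0 min) | 0.400 M | all else is in the flask from the start; the feed brings no volume worth counting | 6.0 min |
| zeta | 0.10 M (in portions, 4, over 5.0 min) | 0.400 M | first portion at the start, last at 5.0 min | 6.0 min |
| epsilon | 0.10 M | 0.400 M | everything together at the start | 6.0 min |

- autumn (time / min: triple product / %, over-reaction product / %): 0.250: 37.7, 0.4; 0.417: 60.1, 2.2; 0.667: 75.4, 3.1; 1.00: 85.0, 5.1; 1.50: 86.1, 9.2; 2.50: 85.2, 16.3; 4.00: 77.5, 22.6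
- spring (time / min: triple product / %, over-reaction product / %): 0.200: 25.9, 1.4; 0.500: 53.4, 0.5; 1.00: 69.9, 0.9; 1.50: 75.4, 3.2; 2.00: 79.4, 3.5; 3.00: 82.0, 3.7; 4.00: 82.3, 4.3
- noon (time / min: triple product / %, over-reaction product / %): 0.500: 30.8, 0; 1.00: 34.4, 0; 1.50: 35.1, 0; 2.00: 33.6, 1.1; 2.50: 33.8, 0; 3.00: 35.6, 0; 4.00: 33.6, 0

(readings scatter by 1 percentage point)



- the flask that comes out highest in share of triple product in triple product plus over-reaction product, or "all alike" when all lie within 1.5 percentage points (delta / beta / zeta / epsilon / all alike)
- share of triple product in triple product plus over-reaction product at the end, delta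
- share of triple product in triple product plus over-reaction product at the end, beta
- share of triple product in triple product plus over-reaction product at the end, zeta
- share of triple product in triple product plus over-reaction product at the end, epsilon

Start with the easy step: triple product takes 3 reagent per substrate, so 0.400 M of reagent against 0.10 M of substrate leaves 0.100 M spare. Since that spare amount equals the substrate charge and each over-reaction uses one reagent and one triple product, the two stay equal, a second-order decay with equal concentrations, and over-reaction product over triple product grows in step with time.

The autumn run reads 22.6% over-reaction product against 77.5% triple product at 4.00 min. So the over-reaction time, the time at which the two stand equal in a flask with these charges, reads 13.7 min. The share, or selectivity, is then 1/(1 + clock/over-reaction time), where the clock is the time finished product has stood with the spare amount of reagent.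

In epsilon the clock is the full 6.0 min, which gives 69.6%. In delta the feed covers 3 reagent per substrate at 3.75 min, so the clock is 2.25 min and the share 85.9%. In beta, fed substrate meets more reagent than the spare amount but for less time; weighting each minute by reagent over spare and averaging over the feed gives a clock of 6.00 min, about that of epsilon. I place zeta, a coarser feed, near these two without a number.

The forecast picks delta, with 85% (81% to 89%) against 69% for beta, 65% for zeta and 69% for epsilon: “Selectivity therefore depends on how long” finished triple product sits with spare reagent.

The flasks give delta highest: delta 86.6%, beta 70.5%, zeta 66.9%, epsilon 70.1%.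

    substrate + reagent → mono adduct + released group (k = 0.591 M⁻¹ s⁻¹)
    reagent + mono adduct → bis adduct + released group (k = 0.382 M⁻¹ s⁻¹)
    reagent + bis adduct → triple product + released group (k = 0.693 M⁻¹ s⁻¹)
    reagent + triple product → over-reaction product (k = 0.0121 M⁻¹ s⁻¹)

With reagent as charged in epsilon, the mono adduct has a half-life of 0.076 min by its step to bis adduct, but at 6.00 min in zeta, with reagent down to 20.9% of its charge, the same step gives 0.36 min. That later half-life in zeta is still shorter than the over-reaction time of 13.7 min, by a factor of 38.1.

Now take zeta left until 25 min, with the same charges: the clock counted from the start gives 35.4%. The flask gives 35.5%.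

(The numbers in the tables were computed for substances that don't exist, noise included.)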